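**Retrosynthetic overview**
1. The target is the desilylated keto form of a bis-silyl dienone; the C9 ketone/C10 methylene is the tautomer that a 9-phenanthrol adopts once ring C is no longer aromatic.
2. Key disconnection: the O–C4 bond of the oxazolidine, made by iodine(III) dearomatisation of a flat 1-phenanthrol whose 4-aminobutanal chain on N(C3) has closed to a pyrrolidin-2-ol. The same operation forms the pyrrolidine, the oxazolidine, the dienone and both stereocentres.
3. Enabling feature: ring C is a 4-alkoxy-4-methylcyclohexa-2,5-dienone (p-quinol ether). C4 (CH3, O) is para to the C1 carbonyl and adjacent to C3–N, so the aminal oxygen on the N-substituent can close a five-membered ring onto the para carbon of the oxidised phenol.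
4. The phenanthrene comes from one hexasubstituted ring C arene carrying I, Br and Cl, used in that order: Suzuki biaryl bond (C4a–C4b), ketone α-arylation (C10–C10a, closes ring B), Buchwald–Hartwig amination (C3–N).
5. Ring order: A and C (arenes) → B → pyrrolidine → oxazolidine (with dearomatisation of C).

Key step: step 12

Assumption: the (R,R) antipode of the lactate-derived aryl-λ3-iodane is taken as the one that gives the (4R) series; if the sense of induction is opposite, the (S,S) reagent is used with no other change.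
Remark: phenanthrene locants (C1–C10a) are used for the core; C2' is the aminal carbon of the pyrrolidine.

**Step 1**
Reactants: 1 2-methoxy-4-methylphenol
Product: 2 2-bromo-6-methoxy-4-methylphenol
Conditions: NBS (1.0 equiv), MeCN, 0 °C → rt
Reagents that add atoms: N-bromosuccinimide, BrN1C(=O)CCC1=O
Why: Electrophilic aromatic bromination; the free OH directs to its only open ortho position because the para position carries the methyl group.

**Step 2**
Reactants: 2 2-bromo-6-methoxy-4-methylphenol
Product: 3 2-bromo-3-iodo-6-methoxy-4-methylphenol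
Conditions: NIS (1.05 equiv), TFA (cat.), MeCN, 0 °C → rt
Reagents that add atoms: N-iodosuccinimide, IN1C(=O)CCC1=O
Why: Electrophilic aromatic iodination; with the ortho and para positions of the OH occupied, the methoxy group should steer I+ to its para position, as in the second halogenation of 5-halovanillins.

**Step 3**
Reactants: 3 2-bromo-3-iodo-6-methoxy-4-methylphenol
Product: 4 1-(benzyloxy)-2-bromo-3-iodo-6-methoxy-4-methylbenzene
Conditions: BnBr, K2CO3, DMF, rt
Reagents that add atoms: benzyl bromide, BrCc1ccccc1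
Why: Williamson ether synthesis on the phenoxide; the benzyl group blocks the phenol through the later halogenation and the three couplings.

**Step 4**
Reactants: 4 1-(benzyloxy)-2-bromo-3-iodo-6-methoxy-4-methylbenzene
Product: 5 1-(benzyloxy)-2-bromo-5-chloro-3-iodo-6-methoxy-4-methylbenzene
Conditions: NCS (1.1 equiv), HCl (cat.), MeCN, 50 °C, dark
Reagents that add atoms: N-chlorosuccinimide, ClN1C(=O)CCC1=O
Why: Electrophilic aromatic chlorination at the single remaining ring C–H, which is ortho to the methoxy group.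

**Step 5**
Reactants: 6 1-bromo-3,5-dimethoxybenzene
Product: 8 1-(2-bromo-6-hydroxy-4-methoxyphenyl)ethan-1-one, via dimethoxy ketone 7 (not isolated)
Conditions: AcCl (1.2 equiv), AlCl3 (3 equiv), CH2Cl2, 0 °C → reflux
Reagents that add atoms: acetyl chloride, CC(Cl)=O
Why: Friedel–Crafts acylation para to one OMe and ortho to the other (the site between the two OMe groups is more hindered), followed in the same pot by AlCl3-chelation-controlled cleavage of the methyl ether ortho to the new ketone.

**Step 6**
Reactants: 8 1-(2-bromo-6-hydroxy-4-methoxyphenyl)ethan-1-one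
Product: 9 1-{2-bromo-4-methoxy-6-[(triisopropylsilyl)oxy]phenyl}ethan-1-one
Conditions: TIPSOTf, 2,6-lutidine, CH2Cl2, 0 °C → rt
Reagents that add atoms: triisopropylsilyl triflate, CC(C)[Si](OS(=O)(=O)C(F)(F)F)(C(C)C)C(C)C
Why: O-silylation of the chelated phenol with a silyl triflate, which overcomes the hydrogen bond to the ketone.

**Step 7**
Reactants: 9 1-{2-bromo-4-methoxy-6-[(triisopropylsilyl)oxy]phenyl}ethan-1-one; 5 1-(benzyloxy)-2-bromo-5-chloro-3-iodo-6-methoxy-4-methylbenzene
Product: 11 1-{3'-(benzyloxy)-2'-bromo-5'-chloro-4',5-dimethoxy-6'-methyl-3-[(triisopropylsilyl)oxy]-[1,1'-biphenyl]-2-yl}ethan-1-one, via arylboronate 10 (not isolated)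
Conditions: B2pin2, XPhos Pd G2 (cat.), KOAc, dioxane, 90 °C; then 5, aq K3PO4, 80 °C
Reagents that add atoms: none
Why: One-pot Miyaura borylation and Suzuki–Miyaura coupling; oxidative addition should take the C–I bond of 5 ahead of its C–Br and C–Cl bonds.

**Step 8**
Reactants: 11 the biaryl methyl ketone of step 7
Product: 12 1-(benzyloxy)-3-chloro-2,6-dimethoxy-4-methyl-8-[(triisopropylsilyl)oxy]phenanthren-9-ol
Conditions: Pd2(dba)3 (cat.), XPhos (cat.), K3PO4, toluene, 100 °C
Reagents that add atoms: none
Why: Palladium-catalysed intramolecular α-arylation of the methyl ketone at the aryl bromide (six-membered ring closure, C–Br ahead of the hindered C–Cl); the 10H-phenanthren-9-one formed tautomerises to the aromatic 9-phenanthrol.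

**Step 9**
Reactants: 12 1-(benzyloxy)-3-chloro-2,6-dimethoxy-4-methyl-8-[(triisopropylsilyl)oxy]phenanthren-9-ol
Product: 13 1-(benzyloxy)-3-chloro-2,6-dimethoxy-4-methyl-8,9-bis[(triisopropylsilyl)oxy]phenanthrene
Conditions: TIPSOTf, 2,6-lutidine, CH2Cl2, 0 → 40 °C
Reagents that add atoms: triisopropylsilyl triflate, CC(C)[Si](OS(=O)(=O)C(F)(F)F)(C(C)C)C(C)C
Why: O-silylation of the phenanthrol; because both peri oxygens end as TIPS ethers, any O8/O9 silyl migration in 12 has no consequence.

**Step 10**
Reactants: 13 1-(benzyloxy)-3-chloro-2,6-dimethoxy-4-methyl-8,9-bis[(triisopropylsilyl)oxy]phenanthrene; 14 4,4-diethoxybutan-1-amine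
Product: 15 1-(benzyloxy)-N-(4,4-diethoxybutyl)-2,6-dimethoxy-4-methyl-8,9-bis[(triisopropylsilyl)oxy]phenanthren-3-amine
Conditions: BrettPhos Pd G3 (cat.), NaOtBu, toluene, 100 °C
Reagents that add atoms: none
Why: Buchwald–Hartwig amination of the remaining aryl chloride with a primary alkylamine, using a bulky biarylphosphine of the kind established for ortho,ortho-disubstituted aryl chlorides and monoarylation.

**Step 11**
Reactants: 15 the N-(4,4-diethoxybutyl) benzyl ether of step 10
Product: 16 3-[(4,4-diethoxybutyl)amino]-2,6-dimethoxy-4-methyl-8,9-bis[(triisopropylsilyl)oxy]phenanthren-1-ol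
Conditions: H2 (1 atm), 10% Pd/C, EtOAc, rt
Reagents that add atoms: none
Why: Hydrogenolysis of the benzyl ether; the silyl ethers, the acetal and the arylamine should be inert.

**Step 12**
Reactants: 16 3-[(4,4-diethoxybutyl)amino]-2,6-dimethoxy-4-methyl-8,9-bis[(triisopropylsilyl)oxy]phenanthren-1-ol
Product: 19 (4R,2'S)-2,6-dimethoxy-4-methyl-8,9-bis[(triisopropylsilyl)oxy]-4H-phenanthren-1-one bridged by pyrrolidine (N1'–C3 and C2'–O–C4), via amino aldehyde 17 (not isolated), via pyrrolidin-2-ol 18 (not isolated)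
Conditions: 1 M aq HCl, THF, 0 °C → rt; NaHCO3 work-up; then (R,R)-ArI(OAc)2 (1.1 equiv; Ar = 2,6-bis{[(2R)-1-methoxy-1-oxopropan-2-yl]oxy}phenyl), CH2Cl2, −40 °C
Reagents that add atoms: water, O
Why: Proposed new method: dilute acid unmasks the aldehyde of 16 and the arylamine nitrogen adds to it (5-exo-trig) to give the N-aryl pyrrolidin-2-ol 18, whose only free phenol (C1–OH) exchanges onto the chiral aryl-λ3-iodane; the hemiaminal oxygen, held on the nitrogen at C3, then attacks C4 (para to the activated oxygen) as the iodoarene leaves, closing the oxazolidine as a five-membered ring that contains the C3–C4 bond of the former arene and leaving the C1 ketone. The closest known reaction type is the iodine(III)-mediated oxidative dearomatisation of phenols and naphthols by tethered oxygen nucleophiles (spirolactonisation, spiroetherification) and the hydroxylative para-dearomatisation to p-quinols, both known in enantioselective form with C2-symmetric lactate-derived iodanes; a hemiaminal oxygen made in situ and a ring-fusing para attack have not been shown. The C4 stereocentre should be set by the chiral iodane during the associative C–O bond formation (reagent control on a flat, achiral arene). The aminal carbon is not controlled separately: 18 epimerises freely through ring opening, only the cis-fused pyrrolo-oxazolidine can form, and the epimer with the pyrrolidine ring anti to the C4 methyl group (aminal H syn to CH3) is expected as the less congested and thermodynamically preferred one. The step needs para (C4) over ortho (C2) attack and oxidation of ring C only: attack at the OMe-bearing C2 would give an ionisable mixed ketal that reverts whereas C4 attack gives the vinylogous-amide-stabilised cross-conjugated dienone, and O8 and O9 are silylated so that rings A and B cannot bind the iodane.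

**Step 13**
Reactants: 19 the bis-silyl dienone of step 12
Product: 20 CNP0528850.1, (4R,2'S)-8-hydroxy-2,6-dimethoxy-4-methyl-4,10-dihydrophenanthrene-1,9-dione bridged by pyrrolidine (N1'–C3 and C2'–O–C4)
Conditions: HF·pyridine, pyridine, THF, 0 °C → rt
Reagents that add atoms: none
Why: Fluoride cleavage of the aryl and dienol silyl ethers; the freed C9 dienol should ketonise by protonation at C10 to the aryl ketone hydrogen-bonded to 8-OH, and the non-basic medium leaves C4 and the N,O-acetal untouched.

**Compound list**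
1 | 2-methoxy-4-methylphenol | COc1cc(C)ccc1O | starting material
2 | 2-bromo-6-methoxy-4-methylphenol | COc1cc(C)cc(Br)c1O | intermediate
3 | 2-bromo-3-iodo-6-methoxy-4-methylphenol | COc1cc(C)c(I)c(Br)c1O | intermediate
4 | 1-(benzyloxy)-2-bromo-3-iodo-6-methoxy-4-methylbenzene | COc1cc(C)c(I)c(Br)c1OCc1ccccc1 | intermediate
5 | 1-(benzyloxy)-2-bromo-5-chloro-3-iodo-6-methoxy-4-methylbenzene | COc1c(Cl)c(C)c(I)c(Br)c1OCc1ccccc1 | intermediate
6 | 1-bromo-3,5-dimethoxybenzene | COc1cc(Br)cc(OC)c1 | starting material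
7 | 1-(2-bromo-4,6-dimethoxyphenyl)ethan-1-one (not isolated) | CC(=O)c1c(Br)cc(OC)cc1OC | intermediate
8 | 1-(2-bromo-6-hydroxy-4-methoxyphenyl)ethan-1-one | CC(=O)c1c(Br)cc(OC)cc1O | intermediate
9 | 1-{2-bromo-4-methoxy-6-[(triisopropylsilyl)oxy]phenyl}ethan-1-one | CC(=O)c1c(Br)cc(OC)cc1O[Si](C(C)C)(C(C)C)C(C)C | intermediate
10 | 1-{4-methoxy-2-(4,4,5,5-tetramethyl-1,3,2-dioxaborolan-2-yl)-6-[(triisopropylsilyl)oxy]phenyl}ethan-1-one (not isolated) | CC(=O)c1c(B2OC(C)(C)C(C)(C)O2)cc(OC)cc1O[Si](C(C)C)(C(C)C)C(C)C | intermediate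
11 | 1-{3'-(benzyloxy)-2'-bromo-5'-chloro-4',5-dimethoxy-6'-methyl-3-[(triisopropylsilyl)oxy]-[1,1'-biphenyl]-2-yl}ethan-1-one | CC(=O)c1c(-c2c(C)c(Cl)c(OC)c(OCc3ccccc3)c2Br)cc(OC)cc1O[Si](C(C)C)(C(C)C)C(C)C | intermediate
12 | 1-(benzyloxy)-3-chloro-2,6-dimethoxy-4-methyl-8-[(triisopropylsilyl)oxy]phenanthren-9-ol | Oc1cc2c(OCc3ccccc3)c(OC)c(Cl)c(C)c2c2cc(OC)cc(O[Si](C(C)C)(C(C)C)C(C)C)c12 | intermediate
13 | 1-(benzyloxy)-3-chloro-2,6-dimethoxy-4-methyl-8,9-bis[(triisopropylsilyl)oxy]phenanthrene | CC(C)[Si](Oc1cc2c(OCc3ccccc3)c(OC)c(Cl)c(C)c2c2cc(OC)cc(O[Si](C(C)C)(C(C)C)C(C)C)c12)(C(C)C)C(C)C | intermediate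
14 | 4,4-diethoxybutan-1-amine | CCOC(CCCN)OCC | starting material
15 | 1-(benzyloxy)-N-(4,4-diethoxybutyl)-2,6-dimethoxy-4-methyl-8,9-bis[(triisopropylsilyl)oxy]phenanthren-3-amine | CCOC(CCCNc1c(OC)c(OCc2ccccc2)c2cc(O[Si](C(C)C)(C(C)C)C(C)C)c3c(O[Si](C(C)C)(C(C)C)C(C)C)cc(OC)cc3c2c1C)OCC | intermediate
16 | 3-[(4,4-diethoxybutyl)amino]-2,6-dimethoxy-4-methyl-8,9-bis[(triisopropylsilyl)oxy]phenanthren-1-ol | CCOC(CCCNc1c(OC)c(O)c2cc(O[Si](C(C)C)(C(C)C)C(C)C)c3c(O[Si](C(C)C)(C(C)C)C(C)C)cc(OC)cc3c2c1C)OCC | intermediate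
17 | 4-({1-hydroxy-2,6-dimethoxy-4-methyl-8,9-bis[(triisopropylsilyl)oxy]phenanthren-3-yl}amino)butanal (not isolated) | O=CCCCNc1c(OC)c(O)c2cc(O[Si](C(C)C)(C(C)C)C(C)C)c3c(O[Si](C(C)C)(C(C)C)C(C)C)cc(OC)cc3c2c1C | intermediate
18 | 1-{1-hydroxy-2,6-dimethoxy-4-methyl-8,9-bis[(triisopropylsilyl)oxy]phenanthren-3-yl}pyrrolidin-2-ol, both C2' epimers, interconverting (not isolated) | OC1CCCN1c1c(OC)c(O)c2cc(O[Si](C(C)C)(C(C)C)C(C)C)c3c(O[Si](C(C)C)(C(C)C)C(C)C)cc(OC)cc3c2c1C | intermediate
19 | (4R,2'S)-2,6-dimethoxy-4-methyl-8,9-bis[(triisopropylsilyl)oxy]-4H-phenanthren-1-one in which N1' of a pyrrolidine is on C3 and its C2' is bonded through oxygen to C4; ring B is the C9=C10 silyl dienol ether | COC1=C2N3CCC[C@@H]3O[C@]2(C)C2=C(C=C(O[Si](C(C)C)(C(C)C)C(C)C)c3c(O[Si](C(C)C)(C(C)C)C(C)C)cc(OC)cc32)C1=O | intermediate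
20 | CNP0528850.1: (4R,2'S)-8-hydroxy-2,6-dimethoxy-4-methyl-4,10-dihydrophenanthrene-1,9-dione in which N1' of a pyrrolidine is on C3 and its C2' is bonded through oxygen to C4 (cis-fused pyrrolo-oxazolidine, aminal H syn to the C4 methyl) | COC1=C2N3CCC[C@@H]3O[C@]2(C)C2=C(CC(=O)c3c(O)cc(OC)cc32)C1=O | target

**Step count and risks**
Total steps: 13. Longest linear sequence: 11 steps (steps 1–4 and 7–13, from 1 to 20).

Steps most likely to fail:

1. Step 12 (Proposed new method). Enantioinduction may be lost if the C–O bond forms after dissociation to a free phenoxenium ion. The oxygen may add at C2, or adventitious water at C4. The hemiaminal may dehydrate to the enamine and be oxidised. The aminal centre may be formed with poor control.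
Fallback (known chemistry), from 16 back to 19: 16 is oxidised with a chiral aryl-λ3-iodane in aqueous MeCN, a hydroxylative para-dearomatisation of known enantioselective type, to (4R)-3-[(4,4-diethoxybutyl)amino]-4-hydroxy-2,6-dimethoxy-4-methyl-8,9-bis[(triisopropylsilyl)oxy]-4H-phenanthren-1-one F1, with the acetal intact. Treatment with 1 M HCl in THF then frees the aldehyde, the vinylogous-amide N–H condenses with it, and the tertiary C4–OH captures the cyclic iminium ion (N,O-acetalisation) to give 19.

2. Step 10. Oxidative addition and reductive elimination may be slow at the electron-rich, ortho,ortho-disubstituted aryl chloride. The alkoxide base may cleave the silyl ethers, and hydrodechlorination may compete.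
Fallback, from 13 back to 15: Miyaura borylation of the chloride (B2pin2, XPhos Pd G2, KOAc, dioxane) should give 2-{1-(benzyloxy)-2,6-dimethoxy-4-methyl-8,9-bis[(triisopropylsilyl)oxy]phenanthren-3-yl}-4,4,5,5-tetramethyl-1,3,2-dioxaborolane F2. Copper-mediated azidation (Cu(OAc)2, NaN3, MeOH, air) converts it to 3-azido-1-(benzyloxy)-2,6-dimethoxy-4-methyl-8,9-bis[(triisopropylsilyl)oxy]phenanthrene F3. Staudinger reduction (PPh3, THF/H2O) gives 1-(benzyloxy)-2,6-dimethoxy-4-methyl-8,9-bis[(triisopropylsilyl)oxy]phenanthren-3-amine F4. N-Alkylation with 4-chloro-1,1-diethoxybutane (NaI, K2CO3, DMF, 90 °C) then gives 15.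

3. Step 8. Oxidative addition may fail at the C–Br bond flanked by the benzyloxy group and the aryl ring. The C–Cl bond may react prematurely, or the ketone may undergo aldol self-condensation under base.
Fallback, from 11 back to 12: the potassium enolate of 11 (KOtBu, DMSO or liquid NH3) is cyclised under irradiation by the SRN1 radical-chain enolate arylation, which needs no metal and no oxidative addition. New compound: none F0.

**Further compounds**
F1 | step 12 | (4R)-3-[(4,4-diethoxybutyl)amino]-4-hydroxy-2,6-dimethoxy-4-methyl-8,9-bis[(triisopropylsilyl)oxy]-4H-phenanthren-1-one | CCOC(CCCNC1=C(OC)C(=O)C2=C(c3cc(OC)cc(O[Si](C(C)C)(C(C)C)C(C)C)c3C(O[Si](C(C)C)(C(C)C)C(C)C)=C2)[C@@]1(C)O)OCC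
F2 | step 10 | 2-{1-(benzyloxy)-2,6-dimethoxy-4-methyl-8,9-bis[(triisopropylsilyl)oxy]phenanthren-3-yl}-4,4,5,5-tetramethyl-1,3,2-dioxaborolane | CC(C)[Si](Oc1cc2c(OCc3ccccc3)c(OC)c(B3OC(C)(C)C(C)(C)O3)c(C)c2c2cc(OC)cc(O[Si](C(C)C)(C(C)C)C(C)C)c12)(C(C)C)C(C)C
F3 | step 10 | 3-azido-1-(benzyloxy)-2,6-dimethoxy-4-methyl-8,9-bis[(triisopropylsilyl)oxy]phenanthrene | CC(C)[Si](Oc1cc2c(OCc3ccccc3)c(OC)c(N=[N+]=[N-])c(C)c2c2cc(OC)cc(O[Si](C(C)C)(C(C)C)C(C)C)c12)(C(C)C)C(C)C
F4 | step 10 | 1-(benzyloxy)-2,6-dimethoxy-4-methyl-8,9-bis[(triisopropylsilyl)oxy]phenanthren-3-amine | CC(C)[Si](Oc1cc2c(OCc3ccccc3)c(OC)c(N)c(C)c2c2cc(OC)cc(O[Si](C(C)C)(C(C)C)C(C)C)c12)(C(C)C)C(C)C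
F0 | step 8 | none | none
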